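**Late rise.** Late in both earlier runs the product climbs while the starting material falls: in beta from 12% at 6.00 h to 42% at 12.0 h, in epsilon from 11% at 5.00 h to 36% at 12.0 h. The readings of epsilon bend upward, with 6 percentage points gained in the 3.00 h up to 8.00 h and 19 points in the 4.00 h after it, so I read each slope as an average over a curve. Epsilon carries 63.4 times the base of beta, yet its average slope is lower. At beta's slope the whole charge takes 20.0 h, and at epsilon's 28.0 h. With a scatter of 2 points per reading, I pool the two slopes.

| flask | starting material | base | gas | remark | time |
|---|---|---|---|---|---|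
| beta | 20 mM | 0.0041 mM | 6.7 mM (held) | run made earlier |  |
| epsilon | 20 mM | 0.26 mM | 6.7 mM (held) | run made earlier |  |
| dusk | 20 mM | 0.00500 mM | 6.7 mM (held) |  | 25 h |
| dawn | 20 mM | 0.0150 mM | 6.7 mM (held) |  | 25 h |
| summer | 20 mM | 0.0400 mM | 6.7 mM (held) |  | 25 h |
| noon | 20 mM | 0.120 mM | 6.7 mM (held) |  | 25 h |
| autumn | 20 mM | 0.400 mM | 6.7 mM (held) |  | 25 h |

| run | time / h | product / % | starting material / % |
|---|---|---|---|
| beta | 2.00 | 1 | 97 |
| beta | 4.00 | 2 | 94 |
| beta | 6.00 | 12 | 91 |
| beta | 8.00 | 20 | 78 |
| beta | 10.0 | 27 | 71 |
| beta | 12.0 | 42 | 57 |
| epsilon | 1.00 | 3 | 101 |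
| epsilon | 1.50 | 2 | 103 |
| epsilon | 3.00 | 1 | 100 |
| epsilon | 5.00 | 11 | 94 |
| epsilon | 8.00 | 17 | 80 |
| epsilon | 12.0 | 36 | 64 |

(standard deviation of a reading: 2 percentage points)

- at the start none of the gas is in solution
- "hardly changes" means that all values lie within two and a half points (for a concentration: within two and a half percent of the largest)

* amount of product at the end, in percent of the starting material charged for dusk, dawn, summer, noon, autumn, in this order
* how the row runs (hardly changes / rises, then falls / falls, then rises / rises all the way / falls all the way)

**Two times.** The pooled slope gives 23.3 h, the clearing time, meaning the hours a rise at this average slope needs for the whole charge. At 12.0 h the two runs hold on average 60.5% of the starting material, so at that slope this remainder needs 14.1 h, and 13.0 h remain. The time needed is longer than the time remaining, so I expect 4.79% of the starting material left and 94.8% product along the row. Autumn's base lies above epsilon's, so that point is an extrapolation.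

**The forecast.** It gives 90%, 90%, 90%, 90% and 88%, shape hardly changes, holding that “base is not rate-limiting across this range”.

**The flask.** The row reads 96.3%, 96.2%, 96.1%, 95.7% and 94.1%: it hardly changes.

    gas ⇌ coupling partner, rate k1*(csat - [coupling partner]) (kL = 0.00620 min⁻¹)
    starting material + coupling partner + released group → product + 2 released group (k = 52.0 L² mol⁻² min⁻¹)
    base + released group ⇌ salt, settled at all times (K = 6.20 × 10⁵ L mol⁻¹)
    starting material + coupling partner → product + released group (k = 0.0400 L mol⁻¹ min⁻¹)

Dusk holds coupling partner at 3.65 mM at 12.5 h, against a saturation of 6.7 mM. Dusk's 53.9% of starting material at that time needs 12.6 h by the clearing time, and 12.5 h remain. Autumn stands at 61.6% at that time, so the clearing time leaves 8.01%, and the flask holds 5.88% at 25.0 h.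

The readings were generated by integration for substances that don't exist.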